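A small charge of Q in this flask gives E and, beside it, some D, and the question is how D stands to E.

| setting | south-east | south-west | flask |
|---|---|---|---|
| Q | 0.24 M | 0.24 M | 0.24 M |
| X | 1.5 equiv | 6 equiv | 3.00 equiv |
| J | 0.12 M | 0.12 M | 0.120 M |
| remark | run made earlier | run made earlier |  |
| time |  |  | 10 min |

| run | time / min | D / % | E / % |
|---|---|---|---|
| south-east | 0.667 | 0.1 | 6.1 |
| south-east | 1.00 | 0.3 | 8.1 |
| south-east | 2.00 | 0.7 | 14.8 |
| south-east | 3.00 | 0.8 | 19.9 |
| south-east | 5.00 | 1.8 | 27.9 |
| south-east | 8.00 | 1.5 | 35.6 |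
| south-west | 0.500 | 0.8 | 16.7 |
| south-west | 1.50 | 2.0 | 38.9 |
| south-west | 3.00 | 1.9 | 57.9 |
| south-west | 4.00 | 2.2 | 65.6 |
| south-west | 6.00 | 2.8 | 74.3 |
| south-west | 8.00 | 3.1 | 78.1 |

(scatter of a reading: 0.3 percentage points)

1. ratio of D to E at 6.0 s
2. ratio of D to E at 1.0 min
3. ratio of D to E at 10 min
4. which of D and E there is more of at 10 min

- the numbers in the tables scatter by 0.3 percentage points (one standard deviation)
- a reading or a percentage of E counts all its forms, free or not

Counted as fractions of the Q charged, the early slopes of E in the two runs differ by a factor of 4.12, while their X differs by 4.00, so E reads as first order in X. D keeps pace with E in both runs, so it reads as having the same order, X drops out of the ratio, and the last readings of both runs fold into one number: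

s = (1.5% + 3.1%) / (35.6% + 78.1%) = 0.0405

This selectivity factor s, the fraction of D made per fraction of E made, has to survive a test. Run by run it reads 0.0421 and 0.0397, and at the first south-west reading 0.0479, where a scatter of 0.3 percentage points on 0.8% of D covers the gap, so one number serves. The reckoning here therefore puts the ratio at 0.0405 at each asked time, less firmly at 6.0 s, which lies before the readings, and puts E ahead, since s makes D the lesser product.

The forecast gives 0.041 (0.025 to 0.06) at 6.0 s, 0.041 (0.032 to 0.05) at 1.0 min and 0.041 (0.035 to 0.048) at 10 min, slightly more than s, with E ahead: “The ratio shows no dependence on X, no intercept and no drift”.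

The flask gives 0.0370, 0.0371 and 0.0384, inside those ranges. At 10 min its E, 61.4%, is more than its D, 2.36%, and s times that E gives 2.49% of D.

    Q + X ⇌ E (K = 18.0 M⁻¹, k = 0.270 M⁻¹ min⁻¹)
    Q + X ⇌ D (K = 18.0 M⁻¹, k = 0.0100 M⁻¹ min⁻¹)
    Q + J → Z (k = 0.470 M⁻¹ min⁻¹)
    X ⇌ G (K = 0.0810, k = 0.0950 min⁻¹)
    X + E ⇌ L, settled at all times (K = 3.10 M⁻¹)

Q and X enter both forward steps, so they cancel and the ratio starts at k2/k1, 0.0370, which is kinetic control. In this flask the ratio stands at 0.0384 after the 10 min allowed, whereas with that time limit taken away and ten times the time given, the same flask reads 0.0584. The neighbour with 7.50 equiv of X makes 84.4% of E, on which s gives 3.42% of D; the computed D there is 3.18%, at a ratio of 0.0377.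

(Readings and results are calculated with constants of no real substance, noise included.)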